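The target is cut at the C4–C5' bond between the upper isoflavan (rings A, B, C) and the resorcinol-type ring of the lower one, which is raised afterwards on a bromophenol. Everything rests on pyran ring C. C3 is its only atom that bears ring B, and it lies between O-bound C2 and benzylic C4, so excising C3 leaves the C2=C3 bond of a benzofuran. In the key step an aryl(chloro)carbene carrying ring B inserts into that bond of a 3-silyloxybenzofuran. The furan expands to the 4-pyranone and a complete isoflavone results. Its carbonyl then sets C3 (dynamic kinetic resolution) and C4 (anti Friedel–Crafts attack).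

Key step: step 7

Remark: isoflavan numbering is used (O1, C2, C3, C4, C4a–C8a; primes for the 3-aryl ring; "upper" is the 4-arylated unit, "lower" the other one), and 2,6-dimethoxyphenol, 6-hydroxybenzofuran-3(2H)-one, 2-bromo-5-methoxyphenol and 7-hydroxychroman-4-one are taken as catalogue compounds.

Step 1
Reactants: 1 2,6-dimethoxyphenol
Product: 2 2-(benzyloxy)-1,3-dimethoxybenzene
Conditions: BnBr, K2CO3, DMF, 60 °C
Reagents that add atoms: benzyl bromide, BrCc1ccccc1
Why: Williamson etherification of the phenolate masks the future 3'-OH of ring B as a benzyl ether that should survive base, carbene, acid and hydride conditions and fall only in the last step.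

Step 2
Reactants: 2 2-(benzyloxy)-1,3-dimethoxybenzene
Product: 4 3-(benzyloxy)-2,4-dimethoxybenzonitrile, via N-chlorosulfonyl amide 3 (not isolated)
Conditions: ClSO2NCO, CH2Cl2, 0 °C to rt; then DMF, 0 °C to rt; aqueous work-up
Reagents that add atoms: chlorosulfonyl isocyanate, O=C=NS(=O)(=O)Cl
Why: Friedel–Crafts-type carbamoylation with chlorosulfonyl isocyanate should go to C4 of 2 (ortho to one methoxy group and para to the other, the usual site of 1,2,3-trialkoxybenzenes), and DMF then strips the chlorosulfonic acid unit from 3 to leave the nitrile.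

Step 3
Reactants: 4 3-(benzyloxy)-2,4-dimethoxybenzonitrile
Product: 6 3-(benzyloxy)-2,4-dimethoxybenzamidine hydrochloride, via lithium bis(silyl)amidinate 5 (not isolated)
Conditions: LiN(SiMe3)2, THF, rt to 50 °C; then HCl in EtOH, 0 °C
Reagents that add atoms: lithium bis(trimethylsilyl)amide, [Li]N([Si](C)(C)C)[Si](C)(C)C; hydrogen chloride, Cl
Why: Nucleophilic addition of the silylamide to the nitrile gives amidinate 5, and acidic ethanolysis of both N–Si bonds releases the amidinium chloride (standard nitrile-to-amidine conversion).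

Step 4
Reactants: 6 3-(benzyloxy)-2,4-dimethoxybenzamidine hydrochloride
Product: 7 3-[3-(benzyloxy)-2,4-dimethoxyphenyl]-3-chloro-3H-diazirine (kept as a cold solution)
Conditions: aq NaOCl, LiCl, DMSO–pentane, 0 °C
Reagents that add atoms: sodium hypochlorite, [Na+].[O-]Cl; lithium chloride, [Li+].[Cl-]
Why: The Graham oxidation N-chlorinates the amidine, closes the N–N bond and places chloride on carbon, while the amidinium group should damp electrophilic chlorination of the arene.

Step 5
Reactants: 8 6-hydroxybenzofuran-3(2H)-one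
Product: 9 6-(benzyloxy)benzofuran-3(2H)-one
Conditions: BnBr, K2CO3, DMF, rt
Reagents that add atoms: benzyl bromide, BrCc1ccccc1
Why: Williamson etherification at the phenolate, the most acidic and least hindered site, protects the future 7-OH of ring A.

Step 6
Reactants: 9 6-(benzyloxy)benzofuran-3(2H)-one
Product: 10 {[6-(benzyloxy)benzofuran-3-yl]oxy}(tert-butyl)dimethylsilane
Conditions: TBSOTf, Et3N, CH2Cl2, 0 °C
Reagents that add atoms: tert-butyldimethylsilyl triflate, CC(C)(C)[Si](C)(C)OS(=O)(=O)C(F)(F)F
Why: Soft enolisation and O-silylation is driven by aromatisation to the benzofuran and gives the only possible silyl enol ether, whose C2=C3 bond carries two oxygen donors.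

Step 7
Reactants: 10 {[6-(benzyloxy)benzofuran-3-yl]oxy}(tert-butyl)dimethylsilane; 7 3-[3-(benzyloxy)-2,4-dimethoxyphenyl]-3-chloro-3H-diazirine
Product: 14 7-(benzyloxy)-3-[3-(benzyloxy)-2,4-dimethoxyphenyl]-4H-chromen-4-one, via chlorocarbene 11 (not isolated), via cyclopropane adduct 12 (not isolated), via silyloxychromenylium chloride 13 (not isolated)
Conditions: 10 (1.5 equiv), Na2CO3, PhCF3, 60 °C, slow addition of 7
Reagents that add atoms: none
Why: Thermolysis of 7 releases N2 and singlet chlorocarbene 11, which adds as an electrophile to the C2=C3 silyl enol ether bond of the furan ring of 10 in a [2+1] cheletropic closure of the three-membered ring of 12. Loss of chloride from the benzylic cyclopropane carbon goes together with disrotatory two-electron electrocyclic opening of the old C2–C3 bond, pushed by O1 and the silyloxy group, so that the five-membered furan ring becomes the six-membered pyrylium ring of 13, from which chloride takes the silyl group to leave the 4-pyranone of 14. The closest known reaction type is the Ciamician–Dennstedt halocarbene one-carbon ring expansion, practised with dihalocarbenes on cyclic silyl enol ethers and on benzofurans and with arylchlorocarbenes on indoles and pyrroles. The six-membered ring is therefore not closed by a cyclisation but arises by insertion of the ring-B-bearing carbon between C2 and C4, with two new C–C bonds formed in one operation. The stereocentres of 12 are transient and are erased, so no stereocontrol is needed, and both chloride epimers of 12 should ionise because the trialkoxyaryl group stabilises the developing cation. The selectivity needed is site selectivity for the furan C2=C3 bond over the benzenoid rings, the benzylic C–H bonds and the carbene's own ortho-methoxy C–H bonds, and it is secured by the O1/OSi donor pair on that bond, by the excess of 10 and by the low stationary concentration of 7.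

Step 8
Reactants: 14 7-(benzyloxy)-3-[3-(benzyloxy)-2,4-dimethoxyphenyl]-4H-chromen-4-one
Product: 16 (3R,4R)-7-(benzyloxy)-3-[3-(benzyloxy)-2,4-dimethoxyphenyl]chroman-4-ol (cis), via racemic isoflavanone 15 (not isolated)
Conditions: RuCl[(R,R)-TsDPEN](p-cymene) (2 mol %), HCO2H–Et3N (5:2), EtOAc, 40 °C
Reagents that add atoms: none
Why: In this Noyori–Ikariya asymmetric transfer hydrogenation, conjugate reduction gives 15, whose C3 racemises through the enol, and the (R,R)-catalyst should reduce only the (3R)-ketone from the face anti to the aryl group (dynamic kinetic resolution), which sets C4 as R by catalyst control and C3 as R through the cis preference.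

Step 9
Reactants: 16 (3R,4R)-7-(benzyloxy)-3-[3-(benzyloxy)-2,4-dimethoxyphenyl]chroman-4-ol; 17 2-bromo-5-methoxyphenol
Product: 19 2-bromo-4-{(3R,4S)-7-(benzyloxy)-3-[3-(benzyloxy)-2,4-dimethoxyphenyl]chroman-4-yl}-5-methoxyphenol (3,4-trans), via chroman-4-ylium cation 18 (not isolated)
Conditions: 17 (3 equiv), p-TsOH·H2O (10 mol %), CH2Cl2–(CF3)2CHOH, −20 to 0 °C
Reagents that add atoms: none
Why: In this dehydrative Friedel–Crafts alkylation the acid ionises C4–OH to cation 18 (stabilised by O1 and the para 7-benzyloxy group), and 17 should attack through its carbon para to OH and ortho to OMe on the face anti to the C3 aryl group, whose 2'-methoxy oxygen also screens the syn face, which sets C4 as S and trans to C3.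

Step 10
Reactants: 19 2-bromo-4-{(3R,4S)-7-(benzyloxy)-3-[3-(benzyloxy)-2,4-dimethoxyphenyl]chroman-4-yl}-5-methoxyphenol
Product: 20 (3R,4S)-7-(benzyloxy)-4-[4-(benzyloxy)-5-bromo-2-methoxyphenyl]-3-[3-(benzyloxy)-2,4-dimethoxyphenyl]chromane
Conditions: BnBr, K2CO3, DMF, rt
Reagents that add atoms: benzyl bromide, BrCc1ccccc1
Why: Williamson etherification of the single free phenol removes the acidic proton before the enolate coupling and touches no stereocentre.

Step 11
Reactants: 21 7-hydroxychroman-4-one
Product: 22 7-(benzyloxy)chroman-4-one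
Conditions: BnBr, K2CO3, acetone, reflux
Reagents that add atoms: benzyl bromide, BrCc1ccccc1
Why: Williamson etherification of the phenol gives the base-stable ketone partner for the lower unit.

Step 12
Reactants: 20 (3R,4S)-7-(benzyloxy)-4-[4-(benzyloxy)-5-bromo-2-methoxyphenyl]-3-[3-(benzyloxy)-2,4-dimethoxyphenyl]chromane; 22 7-(benzyloxy)chroman-4-one
Product: 23 7-(benzyloxy)-3-(2-(benzyloxy)-5-{(3R,4S)-7-(benzyloxy)-3-[3-(benzyloxy)-2,4-dimethoxyphenyl]chroman-4-yl}-4-methoxyphenyl)chroman-4-one (both epimers at the new lower C3)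
Conditions: Pd(OAc)2 (5 mol %), XPhos (10 mol %), K3PO4, toluene, 90 °C
Reagents that add atoms: none
Why: Palladium-catalysed ketone α-arylation (Buchwald–Hartwig type) joins the chromanone enolate to the aryl bromide, and the new C3 centre may form as a mixture because it is labile and is resolved dynamically in step 13.

Step 13
Reactants: 23 lower isoflavanone (both C3 epimers)
Product: 24 (3R,4R)-7-(benzyloxy)-3-(2-(benzyloxy)-5-{(3R,4S)-7-(benzyloxy)-3-[3-(benzyloxy)-2,4-dimethoxyphenyl]chroman-4-yl}-4-methoxyphenyl)chroman-4-ol (lower unit cis)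
Conditions: RuCl[(R,R)-TsDPEN](p-cymene) (3 mol %), HCO2H–Et3N (5:2), EtOAc, 40 °C
Reagents that add atoms: none
Why: Noyori–Ikariya transfer hydrogenation with dynamic kinetic resolution, as in step 8, should set the lower C4 as R by catalyst control and the lower C3 as R through hydride delivery anti to the aryl group of the rapidly epimerising ketone, while the remote upper stereocentres have no acidic or reducible neighbour.

Step 14
Reactants: 24 tetrabenzyl lower isoflavan-4-ol
Product: 25 (3R)-3-{2-hydroxy-5-[(3R,4S)-7-hydroxy-3-(3-hydroxy-2,4-dimethoxyphenyl)chroman-4-yl]-4-methoxyphenyl}chroman-7-ol (CNP0202416.1)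
Conditions: H2 (1 atm), Pd/C, EtOH–EtOAc–AcOH, rt
Reagents that add atoms: none
Why: Catalytic hydrogenolysis should cleave the four benzyl ethers and the benzylic C4–OH of the lower unit (activated by the para oxygen) in one operation, while the diarylmethine C–C bonds, the methyl ethers and the three remaining stereocentres are not touched.

Compound list
1 | 2,6-dimethoxyphenol | COc1cccc(OC)c1O | starting material
2 | 2-(benzyloxy)-1,3-dimethoxybenzene | COc1cccc(OC)c1OCc1ccccc1 | intermediate
3 | 3-(benzyloxy)-N-(chlorosulfonyl)-2,4-dimethoxybenzamide | O=C(NS(=O)(=O)Cl)c1ccc(OC)c(OCc2ccccc2)c1OC | intermediate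
4 | 3-(benzyloxy)-2,4-dimethoxybenzonitrile | N#Cc1ccc(OC)c(OCc2ccccc2)c1OC | intermediate
5 | lithium 3-(benzyloxy)-2,4-dimethoxy-N,N'-bis(trimethylsilyl)benzamidinate | [Li]N([Si](C)(C)C)C(=N[Si](C)(C)C)c1ccc(OC)c(OCc2ccccc2)c1OC | intermediate
6 | 3-(benzyloxy)-2,4-dimethoxybenzamidine hydrochloride | Cl.N=C(N)c1ccc(OC)c(OCc2ccccc2)c1OC | intermediate
7 | 3-[3-(benzyloxy)-2,4-dimethoxyphenyl]-3-chloro-3H-diazirine | ClC1(N=N1)c1ccc(OC)c(OCc2ccccc2)c1OC | intermediate
8 | 6-hydroxybenzofuran-3(2H)-one | O=C1COc2cc(O)ccc12 | starting material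
9 | 6-(benzyloxy)benzofuran-3(2H)-one | O=C1COc2cc(OCc3ccccc3)ccc12 | intermediate
10 | {[6-(benzyloxy)benzofuran-3-yl]oxy}(tert-butyl)dimethylsilane | CC(C)(C)[Si](C)(C)Oc1coc2cc(OCc3ccccc3)ccc12 | intermediate
11 | [3-(benzyloxy)-2,4-dimethoxyphenyl]chlorocarbene | Cl[C]c1ccc(OC)c(OCc2ccccc2)c1OC | intermediate
12 | 4-(benzyloxy)-1-[3-(benzyloxy)-2,4-dimethoxyphenyl]-6b-(tert-butyldimethylsilyloxy)-1-chloro-1a,6b-dihydro-1H-cyclopropa[b][1]benzofuran (racemic, both C1 epimers) | CC(C)(C)[Si](C)(C)OC12c3ccc(OCc4ccccc4)cc3OC1C2(Cl)c1ccc(OC)c(OCc2ccccc2)c1OC | intermediate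
13 | 7-(benzyloxy)-3-[3-(benzyloxy)-2,4-dimethoxyphenyl]-4-(tert-butyldimethylsilyloxy)chromenylium chloride | CC(C)(C)[Si](C)(C)Oc1c(-c2ccc(OC)c(OCc3ccccc3)c2OC)c[o+]c2cc(OCc3ccccc3)ccc12.[Cl-] | intermediate
14 | 7-(benzyloxy)-3-[3-(benzyloxy)-2,4-dimethoxyphenyl]-4H-chromen-4-one | O=c1c(-c2ccc(OC)c(OCc3ccccc3)c2OC)coc2cc(OCc3ccccc3)ccc12 | intermediate
15 | 7-(benzyloxy)-3-[3-(benzyloxy)-2,4-dimethoxyphenyl]chroman-4-one (racemic) | O=C1c2ccc(OCc3ccccc3)cc2OCC1c1ccc(OC)c(OCc2ccccc2)c1OC | intermediate
16 | (3R,4R)-7-(benzyloxy)-3-[3-(benzyloxy)-2,4-dimethoxyphenyl]chroman-4-ol | O[C@H]1c2ccc(OCc3ccccc3)cc2OC[C@H]1c1ccc(OC)c(OCc2ccccc2)c1OC | intermediate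
17 | 2-bromo-5-methoxyphenol | COc1ccc(Br)c(O)c1 | starting material
18 | (3R)-7-(benzyloxy)-3-[3-(benzyloxy)-2,4-dimethoxyphenyl]chroman-4-ylium (ion pair with the catalyst anion) | [CH+]1c2ccc(OCc3ccccc3)cc2OC[C@H]1c1ccc(OC)c(OCc2ccccc2)c1OC | intermediate
19 | 2-bromo-4-{(3R,4S)-7-(benzyloxy)-3-[3-(benzyloxy)-2,4-dimethoxyphenyl]chroman-4-yl}-5-methoxyphenol | COc1cc(O)c(Br)cc1[C@@H]1c2ccc(OCc3ccccc3)cc2OC[C@H]1c1ccc(OC)c(OCc2ccccc2)c1OC | intermediate
20 | (3R,4S)-7-(benzyloxy)-4-[4-(benzyloxy)-5-bromo-2-methoxyphenyl]-3-[3-(benzyloxy)-2,4-dimethoxyphenyl]chromane | COc1cc(OCc2ccccc2)c(Br)cc1[C@@H]1c2ccc(OCc3ccccc3)cc2OC[C@H]1c1ccc(OC)c(OCc2ccccc2)c1OC | intermediate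
21 | 7-hydroxychroman-4-one | O=C1CCOc2cc(O)ccc12 | starting material
22 | 7-(benzyloxy)chroman-4-one | O=C1CCOc2cc(OCc3ccccc3)ccc12 | intermediate
23 | 7-(benzyloxy)-3-(2-(benzyloxy)-5-{(3R,4S)-7-(benzyloxy)-3-[3-(benzyloxy)-2,4-dimethoxyphenyl]chroman-4-yl}-4-methoxyphenyl)chroman-4-one (both lower C3 epimers) | COc1cc(OCc2ccccc2)c(C2COc3cc(OCc4ccccc4)ccc3C2=O)cc1[C@@H]1c2ccc(OCc3ccccc3)cc2OC[C@H]1c1ccc(OC)c(OCc2ccccc2)c1OC | intermediate
24 | (3R,4R)-7-(benzyloxy)-3-(2-(benzyloxy)-5-{(3R,4S)-7-(benzyloxy)-3-[3-(benzyloxy)-2,4-dimethoxyphenyl]chroman-4-yl}-4-methoxyphenyl)chroman-4-ol | COc1cc(OCc2ccccc2)c([C@@H]2COc3cc(OCc4ccccc4)ccc3[C@@H]2O)cc1[C@@H]1c2ccc(OCc3ccccc3)cc2OC[C@H]1c1ccc(OC)c(OCc2ccccc2)c1OC | intermediate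
25 | (3R)-3-{2-hydroxy-5-[(3R,4S)-7-hydroxy-3-(3-hydroxy-2,4-dimethoxyphenyl)chroman-4-yl]-4-methoxyphenyl}chroman-7-ol | COc1cc(O)c([C@@H]2COc3cc(O)ccc3C2)cc1[C@@H]1c2ccc(O)cc2OC[C@H]1c1ccc(OC)c(O)c1OC | target

Total step count: 14. Longest linear sequence: 11 steps (1–4, 7–10, 12–14).

Steps most likely to fail

Step 7. The carbene may be consumed before it reaches the furan bond, by 1,5-C–H insertion into its own ortho-methoxy group or by azine formation with unreacted diazirine. The electron-rich diazirine may also suffer ring chlorination or decomposition while it is made and stored. In the fallback the ring expansion is kept, but the aryl group is brought in afterwards by cross-coupling.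
- From 10, dibromocarbene (CHBr3, KOt-Bu, pentane, −20 °C to rt) should give the dibromocyclopropane adduct F1. On warming it opens with loss of the silyl bromide to 7-(benzyloxy)-3-bromo-4H-chromen-4-one F2.
- From 2, NBS (MeCN, 0 °C) should give 3-(benzyloxy)-1-bromo-2,4-dimethoxybenzene F3. Miyaura borylation (B2pin2, Pd(dppf)Cl2, KOAc, dioxane, 90 °C) then gives the pinacol boronate F4.
- Suzuki–Miyaura coupling of F2 and F4 (Pd(PPh3)4, K2CO3, dioxane–water, 80 °C) comes back to the route at 14. Compounds 3 to 7 are then not needed.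

Step 9. The cation may lose the C3 proton instead of being arylated. Reversible elimination and reprotonation would erode the C3 configuration, and attack by the trialkoxyaryl ring of a second molecule would cause oligomerisation. In the fallback the Brønsted-acid ionisation of the alcohol is replaced by a storable thioether that is ionised by a thiophilic silver salt in a buffered aprotic medium, so no proton source can return an alkene to the cation.
- From 16, diphenyl disulfide and n-Bu3P (THF, rt, substitution with inversion) should give (3R,4S)-7-(benzyloxy)-3-[3-(benzyloxy)-2,4-dimethoxyphenyl]-4-(phenylsulfanyl)chromane F5.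
- F5 is treated with AgBF4 and 2,6-di-tert-butyl-4-methylpyridine in CH2Cl2 at −78 to −20 °C in the presence of 17. The route is rejoined at 19.

Step 12. Slow oxidative addition and reductive elimination at the hindered ortho-benzyloxy aryl bromide would leave the chromanone enolate time for retro-oxa-Michael opening and self-condensation. In the fallback the polarity of the bond formation is inverted, so that neither an enolate nor a base is present.
- From 22, α-bromination (CuBr2, EtOAc–CHCl3, reflux) should give racemic 7-(benzyloxy)-3-bromochroman-4-one F6.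
- From 20, bromine–lithium exchange (n-BuLi, THF, −78 °C) should give the aryllithium F7, and ZnCl2 then the arylzinc chloride F8.
- F8 is coupled with F6 in a nickel-catalysed Negishi α-arylation (NiCl2·glyme, pybox ligand, THF–glyme, −20 °C). The route is rejoined at 23.

Further compounds
F1 | step 7 | 4-(benzyloxy)-1,1-dibromo-6b-(tert-butyldimethylsilyloxy)-1a,6b-dihydro-1H-cyclopropa[b][1]benzofuran (racemic) | CC(C)(C)[Si](C)(C)OC12c3ccc(OCc4ccccc4)cc3OC1C2(Br)Br
F2 | step 7 | 7-(benzyloxy)-3-bromo-4H-chromen-4-one | O=c1c(Br)coc2cc(OCc3ccccc3)ccc12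
F3 | step 7 | 3-(benzyloxy)-1-bromo-2,4-dimethoxybenzene | COc1ccc(Br)c(OC)c1OCc1ccccc1
F4 | step 7 | 2-[3-(benzyloxy)-2,4-dimethoxyphenyl]-4,4,5,5-tetramethyl-1,3,2-dioxaborolane | COc1ccc(B2OC(C)(C)C(C)(C)O2)c(OC)c1OCc1ccccc1
F5 | step 9 | (3R,4S)-7-(benzyloxy)-3-[3-(benzyloxy)-2,4-dimethoxyphenyl]-4-(phenylsulfanyl)chromane | c1ccccc1S[C@@H]1c2ccc(OCc3ccccc3)cc2OC[C@H]1c1ccc(OC)c(OCc2ccccc2)c1OC
F6 | step 12 | 7-(benzyloxy)-3-bromochroman-4-one (racemic) | O=C1c2ccc(OCc3ccccc3)cc2OCC1Br
F7 | step 12 | aryllithium derived from 20 (Li in place of Br) | COc1cc(OCc2ccccc2)c([Li])cc1[C@@H]1c2ccc(OCc3ccccc3)cc2OC[C@H]1c1ccc(OC)c(OCc2ccccc2)c1OC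
F8 | step 12 | arylzinc chloride derived from 20 (ZnCl in place of Br) | COc1cc(OCc2ccccc2)c([Zn]Cl)cc1[C@@H]1c2ccc(OCc3ccccc3)cc2OC[C@H]1c1ccc(OC)c(OCc2ccccc2)c1OC
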